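The 2(5H)-furanone is read as an oxidised furan: ring O1 with its two neighbours, the lactone carbon C2 and the alkyl-bearing C5, is carried by O1, C5 and C2 of a 2-alkyl-4-methyloxazole, and C3(CH3)=C4(CO2H) by a but-2-ynoate. One thermal Diels–Alder/retro-Diels–Alder operation bonds both alkyne carbons to these two oxazole carbons and expels the temporary N=C(CH3) bridge as acetonitrile, which gives the fully substituted furan-3-carboxylate. Singlet oxygen then raises the unsubstituted furan carbon to the lactone carbonyl, and asymmetric transfer hydrogenation of the ring-opened keto acid sets the (R) stereocenter before relactonisation.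

Key step: step 5

Remark on the chemistry: a tert-butyl ester is assumed to survive 180 °C for the duration of step 5 as long as no acid is present (the oxazole buffers the mixture). Compounds 1, 5 and 8 are commercial.

Step 1
Reactants: 1 14-hydroxytetradecanoic acid
Product: 2 14-acetoxytetradecanoic acid
Conditions: Ac2O, pyridine, DMAP (cat.), CH2Cl2, 0 °C to rt; then H2O
Reagents that add atoms: acetic anhydride, CC(=O)OC(C)=O
Why: DMAP-catalysed O-acylation (nucleophilic acyl substitution) of the primary alcohol; any mixed anhydride formed at the carboxyl group is hydrolysed in the aqueous quench, and no stereocenter is involved.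

Step 2
Reactants: 2 14-acetoxytetradecanoic acid
Product: 4 14-acetoxytetradecanamide, via acid chloride 3 (not isolated)
Conditions: (COCl)2, DMF (cat.), CH2Cl2, 0 °C to rt; concentrate; then NH3 (0.5 M in 1,4-dioxane), 0 °C
Reagents that add atoms: ammonia, N
Why: Vilsmeier-type activation of the acid to the acyl chloride followed by aminolysis (nucleophilic acyl substitution), which at 0 °C should be far faster than attack of ammonia on the primary acetate.

Step 3
Reactants: 4 14-acetoxytetradecanamide; 5 chloroacetone (1-chloropropan-2-one)
Product: 7 2-(13-acetoxytridecyl)-4-methyloxazole, via hydroxyoxazoline 6 (not isolated)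
Conditions: CaCO3, toluene, 110 °C
Reagents that add atoms: none
Why: Blümlein–Lewy oxazole synthesis, in which O-alkylation of the amide by the chloroketone, closure of nitrogen onto the ketone and dehydration of hydroxyoxazoline 6 should give the 2,4-disubstituted oxazole with C5 unsubstituted, while CaCO3 keeps HCl away from the acetate.

Step 4
Reactants: 8 but-2-ynoic acid
Product: 9 tert-butyl but-2-ynoate
Conditions: 2-methylpropene, H2SO4 (cat.), CH2Cl2, sealed vessel, rt
Reagents that add atoms: 2-methylpropene, CC(C)=C
Why: Acid-catalysed addition of the carboxylic acid to 2-methylpropene (esterification through the tert-butyl cation) installs an ester that tolerates neutral heating, amine bases and transfer hydrogenation and is removed at the end by acid.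

Step 5
Reactants: 7 2-(13-acetoxytridecyl)-4-methyloxazole; 9 tert-butyl but-2-ynoate
Product: 11 tert-butyl 2-(13-acetoxytridecyl)-4-methylfuran-3-carboxylate, via bicyclic cycloadduct 10 (not isolated)
Conditions: 1,2-dichlorobenzene, sealed tube, 180 °C (9 in excess)
Reagents that add atoms: none
Why: Normal-electron-demand Diels–Alder addition of the ynoate across C2 and C5 of the oxazole (the 2-azadiene C2=N3–C4=C5) should give the 7-oxa-2-azabicyclo[2.2.1]hepta-2,5-diene 10, which then loses acetonitrile by retro-Diels–Alder reaction to give the aromatic furan. The closest known reaction type is the oxazole–alkyne Diels–Alder/retro-Diels–Alder synthesis of furans. The six-membered ring of the bicycle is closed by a concerted suprafacial [4+2] cycloaddition and opened again by [4+2] cycloreversion, so that the five-membered ring O1–C2–C3–C4–C5 of furan 11 is what remains. No stereocenter survives the step, because both bridgeheads return to trigonal carbons, and the stereocenter of the target is set in step 7. The step needs regioselectivity: oxazole C5, the more nucleophilic diene terminus (para to the 4-methyl group, remote from the 2-alkyl group and not bonded to nitrogen), should bond to the methyl-bearing β-carbon of the ynoate, which places the ester next to the chain-bearing carbon. It also needs the bicycle to lose the nitrile and not the alkyne, which aromatisation to the furan and the volatility of acetonitrile at this temperature should secure.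

Step 6
Reactants: 11 tert-butyl 2-(13-acetoxytridecyl)-4-methylfuran-3-carboxylate
Product: 13 tert-butyl 2-(13-acetoxytridecyl)-2-hydroxy-4-methyl-5-oxo-2,5-dihydrofuran-3-carboxylate, via endoperoxide 12 (not isolated)
Conditions: O2, tetraphenylporphyrin (cat.), visible light, i-Pr2NEt, CH2Cl2, −40 °C to 0 °C; then aq. citric acid
Reagents that add atoms: dioxygen, O=O
Why: [4+2] cycloaddition of singlet oxygen to the furan gives endoperoxide 12, and base-induced Kornblum–DeLaMare fragmentation at the only bridgehead C–H turns that carbon into the lactone carbonyl and leaves the alkyl-bearing carbon as a hemiketal, so only one regioisomer is possible; the hemiketal center is racemic and is erased in step 7.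

Step 7
Reactants: 13 tert-butyl 2-(13-acetoxytridecyl)-2-hydroxy-4-methyl-5-oxo-2,5-dihydrofuran-3-carboxylate
Product: 16 tert-butyl (R)-2-(13-acetoxytridecyl)-4-methyl-5-oxo-2,5-dihydrofuran-3-carboxylate, via keto acid 14 (not isolated), via hydroxy acid 15 (not isolated)
Conditions: RuCl[(R,R)-TsDPEN](p-cymene) (2 mol %), HCO2H/Et3N (1:2), DMF, 40 °C; then 1 M HCl, EtOAc, rt
Reagents that add atoms: none
Why: Noyori-type asymmetric transfer hydrogenation, in which triethylamine opens pseudo-acid 13 to keto carboxylate 14, the ruthenium hydride of the (R,R)-TsDPEN complex is expected (by analogy with aryl alkyl ketones, the alkenyl group taking the place of the aryl group) to deliver hydride to the Si face of the ketone and so set the (R)-carbinol of 15 under catalyst control, and acidification closes the γ-lactone onto the cis carboxyl group without touching the new center.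

Step 8
Reactants: 16 tert-butyl (R)-2-(13-acetoxytridecyl)-4-methyl-5-oxo-2,5-dihydrofuran-3-carboxylate
Product: 17 (R)-2-(13-acetoxytridecyl)-4-methyl-5-oxo-2,5-dihydrofuran-3-carboxylic acid
Conditions: CF3CO2H, CH2Cl2, 0 °C to rt
Reagents that add atoms: none
Why: Acidolysis of the tert-butyl ester (E1 loss of the tert-butyl cation as 2-methylpropene) frees the acid without touching the primary acetate, the lactone or the base-sensitive C5 stereocenter.

Compound list
1 | 14-hydroxytetradecanoic acid | OCCCCCCCCCCCCCC(=O)O | starting material
2 | 14-acetoxytetradecanoic acid | CC(=O)OCCCCCCCCCCCCCC(=O)O | intermediate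
3 | 14-acetoxytetradecanoyl chloride (formed in the flask, not isolated) | CC(=O)OCCCCCCCCCCCCCC(=O)Cl | intermediate
4 | 14-acetoxytetradecanamide | CC(=O)OCCCCCCCCCCCCCC(N)=O | intermediate
5 | chloroacetone (1-chloropropan-2-one) | CC(=O)CCl | starting material
6 | 2-(13-acetoxytridecyl)-4-hydroxy-4-methyl-4,5-dihydrooxazole (formed in the flask, not isolated) | CC(=O)OCCCCCCCCCCCCCC1=NC(C)(O)CO1 | intermediate
7 | 2-(13-acetoxytridecyl)-4-methyloxazole | CC(=O)OCCCCCCCCCCCCCc1nc(C)co1 | intermediate
8 | but-2-ynoic acid | CC#CC(=O)O | starting material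
9 | tert-butyl but-2-ynoate | CC#CC(=O)OC(C)(C)C | intermediate
10 | tert-butyl 1-(13-acetoxytridecyl)-3,5-dimethyl-7-oxa-2-azabicyclo[2.2.1]hepta-2,5-diene-6-carboxylate (racemic; formed in the flask, not isolated) | CC(=O)OCCCCCCCCCCCCCC12OC(C(C)=N1)C(C)=C2C(=O)OC(C)(C)C | intermediate
11 | tert-butyl 2-(13-acetoxytridecyl)-4-methylfuran-3-carboxylate | CC(=O)OCCCCCCCCCCCCCc1occ(C)c1C(=O)OC(C)(C)C | intermediate
12 | tert-butyl 1-(13-acetoxytridecyl)-5-methyl-2,3,7-trioxabicyclo[2.2.1]hept-5-ene-6-carboxylate (racemic; formed in the flask, not isolated) | CC(=O)OCCCCCCCCCCCCCC12OOC(O1)C(C)=C2C(=O)OC(C)(C)C | intermediate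
13 | tert-butyl 2-(13-acetoxytridecyl)-2-hydroxy-4-methyl-5-oxo-2,5-dihydrofuran-3-carboxylate (racemic hemiketal) | CC(=O)OCCCCCCCCCCCCCC1(O)OC(=O)C(C)=C1C(=O)OC(C)(C)C | intermediate
14 | (E)-17-acetoxy-3-(tert-butoxycarbonyl)-2-methyl-4-oxoheptadec-2-enoic acid (carboxyl and acyl groups cis; formed in the flask, not isolated) | OC(=O)/C(C)=C(\C(=O)CCCCCCCCCCCCCOC(C)=O)C(=O)OC(C)(C)C | intermediate
15 | (R,E)-17-acetoxy-3-(tert-butoxycarbonyl)-4-hydroxy-2-methylheptadec-2-enoic acid (formed in the flask, not isolated) | OC(=O)/C(C)=C(\[C@H](O)CCCCCCCCCCCCCOC(C)=O)C(=O)OC(C)(C)C | intermediate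
16 | tert-butyl (R)-2-(13-acetoxytridecyl)-4-methyl-5-oxo-2,5-dihydrofuran-3-carboxylate | CC(=O)OCCCCCCCCCCCCC[C@H]1OC(=O)C(C)=C1C(=O)OC(C)(C)C | intermediate
17 | (R)-2-(13-acetoxytridecyl)-4-methyl-5-oxo-2,5-dihydrofuran-3-carboxylic acid | CC(=O)OCCCCCCCCCCCCC[C@H]1OC(=O)C(C)=C1C(=O)O | target

Total step count: 8. Longest linear sequence: 7 steps (steps 1, 2, 3, 5, 6, 7 and 8, from 14-hydroxytetradecanoic acid); step 4 is a one-step side branch.

The three steps most likely to fail are, in this order, step 5, step 7 and step 6.

For step 5, the bimolecular cycloaddition may stall before useful conversion, because a β-methyl ynoate is a sluggish dienophile toward a dialkyloxazole. Prolonged heating may then erode the regiocontrol or start to cleave the tert-butyl ester. The fallback keeps the same two bond formations in one operation but changes the diene to a mesoionic dipole that reacts at 80 °C. It sets out from acid 2, whose chloride 3 (made as in step 2) is treated with methylamine to give N-methyl-14-acetoxytetradecanamide F1. N-Acylation with bromoacetyl bromide gives N-(bromoacetyl)-N-methyl-14-acetoxytetradecanamide F2, and N,N'-ditosylhydrazine with DBU converts it into N-(diazoacetyl)-N-methyl-14-acetoxytetradecanamide F3. Rh2(OAc)4 (cat.) in toluene at 80 °C in the presence of 9 should generate the isomünchnone 2-(13-acetoxytridecyl)-3-methyl-1,3-oxazol-3-ium-4-olate F4 by attack of the carbenoid on the neighbouring amide oxygen. Its cycloadduct with 9, tert-butyl 1-(13-acetoxytridecyl)-2,5-dimethyl-3-oxo-7-oxa-2-azabicyclo[2.2.1]hept-5-ene-6-carboxylate F5, should lose methyl isocyanate and come back to the route at furan 11.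

For step 7, hydride transfer may show poor facial selectivity on an alkyl alkenyl ketone that has no aryl group, or may compete with conjugate reduction of the electron-poor alkene. The fallback sets out from 13. Alkylation of its carboxylate with MeI and Cs2CO3 in DMF should trap the open form as methyl (E)-17-acetoxy-3-(tert-butoxycarbonyl)-2-methyl-4-oxoheptadec-2-enoate F6. Corey–Bakshi–Shibata reduction ((S)-2-methyl-CBS-oxazaborolidine, BH3·SMe2, toluene, −30 °C), with the branched alkenyl group as the large substituent, should give methyl (R,E)-17-acetoxy-3-(tert-butoxycarbonyl)-4-hydroxy-2-methylheptadec-2-enoate F7. Lactonisation catalysed by pyridinium p-toluenesulfonate, with loss of methanol, returns to the route at 16.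

For step 6, singlet oxygen may add only slowly to the ester-deactivated furan, so that dye bleaching and oxidation of the amine take over, or the endoperoxide may decompose before the base-induced fragmentation. The fallback sets out from 11. NBS with NaHCO3 in aqueous acetone at −15 °C should open the furan oxidatively to the cis keto enal tert-butyl (E)-2-(14-acetoxytetradecanoyl)-3-methyl-4-oxobut-2-enoate F8. Pinnick oxidation of the aldehyde (NaClO2, NaH2PO4, 2-methylbut-2-ene, t-BuOH/H2O) then gives keto acid 14, which closes to pseudo-acid 13, where the route is rejoined.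

Further compounds
F1 | step 5 | N-methyl-14-acetoxytetradecanamide | CC(=O)OCCCCCCCCCCCCCC(=O)NC
F2 | step 5 | N-(bromoacetyl)-N-methyl-14-acetoxytetradecanamide | CC(=O)OCCCCCCCCCCCCCC(=O)N(C)C(=O)CBr
F3 | step 5 | N-(diazoacetyl)-N-methyl-14-acetoxytetradecanamide | CC(=O)OCCCCCCCCCCCCCC(=O)N(C)C(=O)C=[N+]=[N-]
F4 | step 5 | 2-(13-acetoxytridecyl)-3-methyl-1,3-oxazol-3-ium-4-olate | CC(=O)OCCCCCCCCCCCCCC1=[N+](C)C([O-])=CO1
F5 | step 5 | tert-butyl 1-(13-acetoxytridecyl)-2,5-dimethyl-3-oxo-7-oxa-2-azabicyclo[2.2.1]hept-5-ene-6-carboxylate | CC(=O)OCCCCCCCCCCCCCC12OC(C(=O)N1C)C(C)=C2C(=O)OC(C)(C)C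
F6 | step 7 | methyl (E)-17-acetoxy-3-(tert-butoxycarbonyl)-2-methyl-4-oxoheptadec-2-enoate | COC(=O)/C(C)=C(\C(=O)CCCCCCCCCCCCCOC(C)=O)C(=O)OC(C)(C)C
F7 | step 7 | methyl (R,E)-17-acetoxy-3-(tert-butoxycarbonyl)-4-hydroxy-2-methylheptadec-2-enoate | COC(=O)/C(C)=C(\[C@H](O)CCCCCCCCCCCCCOC(C)=O)C(=O)OC(C)(C)C
F8 | step 6 | tert-butyl (E)-2-(14-acetoxytetradecanoyl)-3-methyl-4-oxobut-2-enoate | O=C/C(C)=C(\C(=O)CCCCCCCCCCCCCOC(C)=O)C(=O)OC(C)(C)C
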